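**Retrosynthetic overview**

1. Feature: C10, the quaternary aminal carbon shared by guanidine ring D (N7–C8–N9–C10–C6) and pyrrolidine ring C (C10–C11–C12–C13–N14). With C6 raised to a carbonyl, ring D is an imidazol-4-one whose C10–H gives a planar, aromatic enolate.
2. Endgame: C8–NH2 ⇒ C8–SMe (ammonolysis); N1–C6 (ring B) ⇒ pyrrole N–H + C6 carbinolamine; C6–OH ⇒ C6=O.
3. Key disconnection: C10–C11 and C13–N14 (ring C) ⇒ imidazolone enolate + 1-chloro-3-iodopropane; a chiral phase-transfer cation sets C10.
4. Ring D ⇒ 3-methyl-2-thiohydantoin from MeNCS (fixes the methyl on N7, next to C6) and the mono-acylated aminal of ethyl glyoxylate, ammonia and the pyrrole carboxamide. C8 is carried as SMe and N1 as N-DMB, so that C10–H and N14–H are the only acidic sites in the key step.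
5. Ring order: A (bought) → D → C → B.

Key step: step 5

**Remarks before the steps**

- Numbering is that of the phakellin skeleton: N1 pyrrole N, C6 aminal CH, N7 (NMe), C8, N9, C10 quaternary C, C11–C13, N14, C15 (C=O). DMB = 2,4-dimethoxybenzyl; ArCO = 4,5-dibromo-1-(2,4-dimethoxybenzyl)pyrrole-2-carbonyl.
- Design remark: C8 is carried as the S-methyl isothiourea, not as a Boc-protected amine, because acylation with Boc2O/DMAP could not be confined to the exocyclic nitrogen when an acidic pyrrole N–H and the enolisable C10–H are present. An N-Boc on the pyrrole would also be attacked by the N14 amidate. The pyrrole N–H is benzylated because a free dibromopyrrole N–H is about as acidic as C10–H and would be alkylated by the dihalide.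
- Assumption: the sense of induction of the ammonium catalyst cannot be predicted for this new pronucleophile. Both catalyst enantiomers are available; the one that gives the C10 configuration drawn for 14 is used.
- CIP note: the spatial arrangement at C10 is the same from 13 to 18. The descriptor is S while C8 bears SMe (N9 outranks N14) and R in the target.

**Route**

Step 1
Reactants: 1 4,5-dibromo-1H-pyrrole-2-carboxamide; 2 2,4-dimethoxybenzyl alcohol
Product: 3 4,5-dibromo-1-(2,4-dimethoxybenzyl)-1H-pyrrole-2-carboxamide
Conditions: PPh3, DIAD, THF, 0 °C → rt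
Reagents that add atoms: none
Why: Mitsunobu N-alkylation of the acidic dibromopyrrole N–H by the benzylic alcohol; the primary carboxamide is not acidic enough to react.

Step 2
Reactants: 3 4,5-dibromo-1-(2,4-dimethoxybenzyl)-1H-pyrrole-2-carboxamide; 4 ethyl glyoxylate; 5 1H-benzotriazole
Product: 6 ethyl 2-(benzotriazol-1-yl)-2-(ArCONH)acetate (racemic)
Conditions: toluene, reflux, Dean–Stark
Reagents that add atoms: none
Why: benzotriazole-mediated three-component amidoalkylation (Mannich-type); the amide adds to the glyoxylate aldehyde and benzotriazole replaces the hemiaminal OH as water is removed, which should give a stable N-acylimine equivalent.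

Step 3
Reactants: 6 ethyl 2-(benzotriazol-1-yl)-2-(ArCONH)acetate; 7 methyl isothiocyanate
Product: 10 5-(ArCONH)-3-methyl-2-thioxoimidazolidin-4-one (racemic), via aminal amine 8 (not isolated), via N-methylthiourea 9 (not isolated)
Conditions: NH3 (excess), THF, 0 °C; evaporate; then MeNCS, Et3N, EtOH, rt → 50 °C
Reagents that add atoms: ammonia, N
Why: ammonia displaces benzotriazolide through the N-acylimine (elimination–addition), the new NH2 adds to the isothiocyanate, and the NHMe nitrogen of the thiourea closes on the ester (thiohydantoin synthesis from an α-amino ester and an isothiocyanate), which puts the methyl group on the nitrogen next to the carbonyl (N7) without ambiguity.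

Step 4
Reactants: 10 5-(ArCONH)-3-methyl-2-thioxoimidazolidin-4-one
Product: 11 5-(ArCONH)-3-methyl-2-(methylsulfanyl)-3,5-dihydro-4H-imidazol-4-one (racemic, enolisable at C10)
Conditions: MeI (1.0 equiv), K2CO3 (1.0 equiv), acetone, 0 °C, Ar
Reagents that add atoms: iodomethane, CI
Why: S-alkylation of the thioamide anion of a thiohydantoin, the most nucleophilic site, should give the 2-alkylthio-imidazol-4-one with C8=N9 and no ring N–H; one equivalent of MeI at 0 °C limits C10-methylation.

Step 5
Reactants: 11 5-(ArCONH)-3-methyl-2-(methylsulfanyl)-3,5-dihydro-4H-imidazol-4-one; 12 1-chloro-3-iodopropane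
Product: 14 (5S)-6-(ArCO)-3-methyl-2-(methylsulfanyl)-1,3,6-triazaspiro[4.4]non-1-en-4-one, via chloropropyl imidazolone 13 (not isolated)
Conditions: C2-symmetric N-spiro binaphthyl quaternary ammonium bromide with 3,4,5-trifluorophenyl groups (5 mol %), Cs2CO3 (s), 12 (1.3 equiv), toluene, −20 °C, Ar; filter; then t-BuOK, THF, 0 °C → rt
Reagents that add atoms: none
Why: Proposed new method: solid Cs2CO3 removes C10–H (the only acid of that strength once N1 is benzylated and C8 bears SMe) to give the aromatic imidazol-4-olate, which enters toluene as a tight ion pair with the chiral ammonium cation and attacks the iodide end of 12 through carbon to give 13; t-BuOK then deprotonates N14–H and the amidate displaces chloride. The closest known reactions are the asymmetric phase-transfer alkylation of glycine and α-substituted amino acid Schiff bases with 1-chloro-3-iodopropane followed by N-cyclisation to prolines, and ion-pair-controlled C-alkylation of azlactone and 2-alkylthio-imidazol-4-one enolates; a 5-acylamino-imidazolone forming an N,N-aminal quaternary centre has not been used. Ring C closes 5-exo-tet by N14 at C13. The C10 stereocentre is set in the C-alkylation by the chiral cation, which shields one face of the planar enolate, and cannot racemise afterwards because 13 and 14 have no α-hydrogen. The step needs C- over O6- or N9-alkylation (favoured by the soft primary iodide and the non-polar medium), iodide over chloride displacement in the first stage, and N14 over neutral N9 or amide-O closure (the amidate is the only anionic nucleophile; N-attack gives a five-membered ring, O-attack a seven-membered one).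

Step 6
Reactants: 14 (5S)-6-(ArCO)-3-methyl-2-(methylsulfanyl)-1,3,6-triazaspiro[4.4]non-1-en-4-one
Product: 15 (5S)-6-(ArCO)-3-methyl-2-(methylsulfanyl)-1,3,6-triazaspiro[4.4]non-1-en-4-ol (C6 epimers)
Conditions: NaBH4, MeOH/THF, −20 → 0 °C; AcOH quench
Reagents that add atoms: none
Why: partial reduction of an imide-type carbonyl to the carbinolamine, as in the borohydride reduction of hydantoin and thiohydantoin C4; N7 is an amidine nitrogen and a poor donor, so C6=O is activated while the tertiary pyrrole amide C15 is inert, and the C6 epimer mixture is of no consequence.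

Step 7
Reactants: 15 (5S)-6-(ArCO)-3-methyl-2-(methylsulfanyl)-1,3,6-triazaspiro[4.4]non-1-en-4-ol
Product: 17 (6S,10S)-8-(methylsulfanyl) tetracycle (S-methyl isothiourea analogue of the target), via pyrrole N-H carbinolamine 16 (not isolated)
Conditions: TFA, anisole, 0 → 60 °C
Reagents that add atoms: none
Why: acidolysis of the N-DMB group (cation trapped by anisole), then acid-mediated aminal formation in which the free pyrrole N1 adds to the C6 amidino-iminium or ring-opened aldehyde (N-acyliminium-type cyclisation, 6-exo-trig, ring B); C6 is set S under reversible conditions because only the cis B/D fusion is accessible when C6 and C10 are bridged by N7–C8–N9.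

Step 8
Reactants: 17 (6S,10S)-8-(methylsulfanyl) tetracycle
Product: 18 (-)-7-N-methyldibromophakellin (6S,10R)
Conditions: NH3 (7 M in MeOH), NH4Cl, sealed tube, 70 °C; basic work-up
Reagents that add atoms: ammonia, N
Why: addition–elimination of ammonia at the isothiouronium carbon C8 with loss of methanethiol (classical guanidine synthesis from an S-methyl isothiourea); neither C10 (quaternary) nor C6 (ring-locked aminal) is affected.

**Compound list**

1 | 4,5-dibromo-1H-pyrrole-2-carboxamide | NC(=O)c1cc(Br)c(Br)[nH]1 | starting material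
2 | 2,4-dimethoxybenzyl alcohol | OCc1ccc(OC)cc1OC | starting material
3 | 4,5-dibromo-1-(2,4-dimethoxybenzyl)-1H-pyrrole-2-carboxamide | NC(=O)c1cc(Br)c(Br)n1Cc1ccc(OC)cc1OC | intermediate
4 | ethyl glyoxylate | CCOC(=O)C=O | starting material
5 | 1H-benzotriazole | c1ccc2[nH]nnc2c1 | starting material
6 | ethyl 2-(benzotriazol-1-yl)-2-(ArCONH)acetate (racemic) | CCOC(=O)C(NC(=O)c1cc(Br)c(Br)n1Cc1ccc(OC)cc1OC)n1nnc2ccccc21 | intermediate
7 | methyl isothiocyanate | CN=C=S | starting material
8 | ethyl 2-amino-2-(ArCONH)acetate (racemic) | CCOC(=O)C(N)NC(=O)c1cc(Br)c(Br)n1Cc1ccc(OC)cc1OC | intermediate (not isolated)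
9 | ethyl 2-(ArCONH)-2-(3-methylthioureido)acetate (racemic) | CCOC(=O)C(NC(=S)NC)NC(=O)c1cc(Br)c(Br)n1Cc1ccc(OC)cc1OC | intermediate (not isolated)
10 | 5-(ArCONH)-3-methyl-2-thioxoimidazolidin-4-one (racemic) | CN1C(=O)C(NC(=O)c2cc(Br)c(Br)n2Cc2ccc(OC)cc2OC)NC1=S | intermediate
11 | 5-(ArCONH)-3-methyl-2-(methylsulfanyl)-3,5-dihydro-4H-imidazol-4-one (racemic) | CSC1=NC(NC(=O)c2cc(Br)c(Br)n2Cc2ccc(OC)cc2OC)C(=O)N1C | intermediate (key-step precursor)
12 | 1-chloro-3-iodopropane | ClCCCI | starting material
13 | (S)-5-(ArCONH)-5-(3-chloropropyl)-3-methyl-2-(methylsulfanyl)-3,5-dihydro-4H-imidazol-4-one | CN1C(=O)[C@@](CCCCl)(NC(=O)c2cc(Br)c(Br)n2Cc2ccc(OC)cc2OC)N=C1SC | intermediate (not isolated)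
14 | (5S)-6-(ArCO)-3-methyl-2-(methylsulfanyl)-1,3,6-triazaspiro[4.4]non-1-en-4-one | CN1C(=O)[C@]2(CCCN2C(=O)c2cc(Br)c(Br)n2Cc2ccc(OC)cc2OC)N=C1SC | intermediate (key-step product)
15 | (5S)-6-(ArCO)-3-methyl-2-(methylsulfanyl)-1,3,6-triazaspiro[4.4]non-1-en-4-ol (C6 epimers) | CN1C(O)[C@]2(CCCN2C(=O)c2cc(Br)c(Br)n2Cc2ccc(OC)cc2OC)N=C1SC | intermediate
16 | (5S)-6-(4,5-dibromo-1H-pyrrole-2-carbonyl)-3-methyl-2-(methylsulfanyl)-1,3,6-triazaspiro[4.4]non-1-en-4-ol | CN1C(O)[C@]2(CCCN2C(=O)c2cc(Br)c(Br)[nH]2)N=C1SC | intermediate (not isolated)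
17 | (6S,10S)-8-(methylsulfanyl) tetracycle: the target with SMe in place of NH2 at C8 | CN1C(SC)=N[C@]23CCCN2C(=O)c2cc(Br)c(Br)n2[C@H]13 | intermediate
18 | (-)-7-N-methyldibromophakellin (6S,10R) | CN1C(N)=N[C@]23CCCN2C(=O)c2cc(Br)c(Br)n2[C@H]13 | target

**Step count**

Total steps: 8. Longest linear sequence: 8 (from 1).

**Steps most likely to fail**

Step 5. The ambident enolate may alkylate at O6 or N9 instead of C10, the hindered tertiary enolate may react too slowly with an unactivated primary iodide, or the ion pair may discriminate poorly between the enolate faces. The fallback sets out from 11 and rejoins at 14, and uses the established conjugate-addition reactivity of azlactone-type and imidazol-4-one pronucleophiles. Compound 11 is added to acrolein under a cinchona-derived bifunctional amine–squaramide catalyst (CH2Cl2, −40 °C) to give the C10-(3-oxopropyl) aldehyde F1. The aldehyde closes onto N14–H to the cyclic N-acyl hemiaminal F2. Ionic reduction through the N-acyliminium ion (Et3SiH, BF3·OEt2, CH2Cl2, −78 → −20 °C) should then give 14. The same two bonds, C10–C11 and C13–N14, are formed.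

Step 6. The carbinolamine alkoxide may open to the aldehyde and take up a second hydride (over-reduction), or hydride may add at C8 with loss of methanethiolate. The fallback sets out from 14 and rejoins at 15. The over-reduction is taken to completion with LiBH4 (THF, 0 °C → rt) to give the ring-opened primary alcohol F3. Parikh–Doering oxidation (SO3·pyridine, DMSO, iPr2NEt, 0 °C) should give the α-quaternary aldehyde, which closes with the isothiourea N7–H to carbinolamine 15.

Step 7. In TFA the isothiourea is fully protonated, so ionisation at C6 and the aminal closure may stall; prolonged heating may lead to benzylation of the pyrrole by the DMB cation or loss of bromine. The fallback sets out from 15 and rejoins at 17, and separates deprotection from ring closure. The carbinolamine is acetylated (Ac2O, DMAP, Et3N, CH2Cl2) to the C6 acetate F4. The DMB group is removed at room temperature (TFA, anisole, CH2Cl2) to give the pyrrole N–H acetate F5. Base (K2CO3, MeCN, rt) then closes ring B by attack of the pyrrolide N1 at C6 with loss of acetate, giving 17.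

**Further compounds**

F1 | step 5 | (S)-5-(ArCONH)-3-methyl-2-(methylsulfanyl)-5-(3-oxopropyl)-3,5-dihydro-4H-imidazol-4-one | CN1C(=O)[C@@](CCC=O)(NC(=O)c2cc(Br)c(Br)n2Cc2ccc(OC)cc2OC)N=C1SC
F2 | step 5 | (5S)-6-(ArCO)-7-hydroxy-3-methyl-2-(methylsulfanyl)-1,3,6-triazaspiro[4.4]non-1-en-4-one (C13 epimers) | CN1C(=O)[C@]2(CCC(O)N2C(=O)c2cc(Br)c(Br)n2Cc2ccc(OC)cc2OC)N=C1SC
F3 | step 6 | methyl N-[(S)-1-(ArCO)-2-(hydroxymethyl)pyrrolidin-2-yl]-N'-methylcarbamimidothioate | CNC(SC)=N[C@]1(CO)CCCN1C(=O)c1cc(Br)c(Br)n1Cc1ccc(OC)cc1OC
F4 | step 7 | (5S)-6-(ArCO)-3-methyl-2-(methylsulfanyl)-1,3,6-triazaspiro[4.4]non-1-en-4-yl acetate | CN1C(OC(C)=O)[C@]2(CCCN2C(=O)c2cc(Br)c(Br)n2Cc2ccc(OC)cc2OC)N=C1SC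
F5 | step 7 | (5S)-6-(4,5-dibromo-1H-pyrrole-2-carbonyl)-3-methyl-2-(methylsulfanyl)-1,3,6-triazaspiro[4.4]non-1-en-4-yl acetate | CN1C(OC(C)=O)[C@]2(CCCN2C(=O)c2cc(Br)c(Br)[nH]2)N=C1SC
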